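**Plan**

Locants: ring C5–C10 (C5 bears the side chain C4–C1, C6 the OAc, C8 the lactone O, C10 the C14H2O group); lactone C11 (α), C12 (C=O), C13 (=CH2).
Cuts: the three acyl–O bonds; C11=C13 (from a β-silyl sulfone); C7–C11 together with O8–C12; the C7–C8 epoxide and C7=C8; the ring bond C5–C10, back to a δ-keto ester from (S)-citronellic acid.
Forward: Negishi acylation, Dieckmann-type closure to a 2-alkylcyclohexane-1,3-dione, enol triflate carbonylation, selenenylation/CBS reduction/selenoxide elimination to a 2,5-dienol, epoxidation; the key step then closes a 1-oxa-2-silacyclohexane (C7–C11) and at once the trans-fused lactone; fluoride releases C11=C13 and O6.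
Stereochemistry: C4 from (S)-citronellic acid; C6 by CBS reduction; C7 and C8 by epoxidation anti to the C6 silyloxy group and SN2 inversion at C7.
Enabling feature: on the cyclohexene the C6 oxygen is cis to the C7–C11 bond and the C8 oxygen is trans to it. A C7–C8 epoxide anti to O6 can therefore be opened at C7 from the O6 face by a carbanion held on O6 through silicon, and the epoxide oxygen becomes the lactone oxygen.

Key step: step 14

Step 1
Reactants: 1 (S)-citronellic acid; 2 (4-ethoxy-4-oxobutyl)zinc bromide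
Product: 4 ethyl (7S)-7,11-dimethyl-5-oxododec-10-enoate, via (S)-citronelloyl chloride 3 (not isolated)
Conditions: (COCl)2, DMF (cat.), CH2Cl2, 0 to 23 °C; evaporate; then 2 (1.3 equiv), Pd(PPh3)4 (3 mol %), THF, 0 to 23 °C
Reagents that add atoms: none
Why: Negishi acylation (zerovalent-palladium-catalysed coupling of an alkylzinc halide with an acid chloride) should give the δ-keto ester; the stereocenter is β to the carbonyl and is not touched.

Step 2
Reactants: 4 ethyl (7S)-7,11-dimethyl-5-oxododec-10-enoate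
Product: 5 2-[(2S)-6-methylhept-5-en-2-yl]cyclohexane-1,3-dione
Conditions: KOtBu (2.2 equiv), THF, 0 to 23 °C; then aq. HCl
Reagents that add atoms: none
Why: Dieckmann-type intramolecular Claisen acylation, in which only the ketone α-carbon on the branched side can reach the ester through a six-membered transition state and deprotonation of the 1,3-dione drives the closure.

Step 3
Reactants: 5 2-[(2S)-6-methylhept-5-en-2-yl]cyclohexane-1,3-dione
Product: 6 2-[(2S)-6-methylhept-5-en-2-yl]-3-oxocyclohex-1-en-1-yl trifluoromethanesulfonate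
Conditions: Tf2O, pyridine, CH2Cl2, −78 to 0 °C
Reagents that add atoms: trifluoromethanesulfonic anhydride O=S(=O)(OS(=O)(=O)C(F)(F)F)C(F)(F)F
Why: O-sulfonylation of the dione enol; the two carbonyls are constitutionally equivalent, so a single enol triflate should form.

Step 4
Reactants: 6 2-[(2S)-6-methylhept-5-en-2-yl]-3-oxocyclohex-1-en-1-yl trifluoromethanesulfonate
Product: 7 methyl 2-[(2S)-6-methylhept-5-en-2-yl]-3-oxocyclohex-1-ene-1-carboxylate
Conditions: CO (1 atm), MeOH, Pd(OAc)2 (5 mol %), dppp, Et3N, DMF, 60 °C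
Reagents that add atoms: carbon monoxide [C-]#[O+]; methanol CO
Why: Palladium-catalysed alkoxycarbonylation of an enol triflate installs C14 as an ester, which later deactivates the C5=C10 alkene toward peracid.

Step 5
Reactants: 7 methyl 2-[(2S)-6-methylhept-5-en-2-yl]-3-oxocyclohex-1-ene-1-carboxylate
Product: 9 methyl 2-[(2S)-5-hydroxypentan-2-yl]-3-oxocyclohex-1-ene-1-carboxylate, via methyl 3-oxo-2-[(2S)-5-oxopentan-2-yl]cyclohex-1-ene-1-carboxylate 8 (not isolated)
Conditions: O3, CH2Cl2/MeOH, −78 °C (Sudan Red 7B end point); Me2S; then NaBH(OAc)3, AcOH, 0 °C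
Reagents that add atoms: ozone [O-][O+]=O
Why: Chemoselective ozonolysis of the electron-rich trisubstituted alkene (the ring alkene carries two acceptors) followed by aldehyde-selective hydride reduction should leave the enone intact.

Step 6
Reactants: 9 methyl 2-[(2S)-5-hydroxypentan-2-yl]-3-oxocyclohex-1-ene-1-carboxylate
Product: 10 methyl 2-[(2S)-5-(tert-butyldimethylsilyloxy)pentan-2-yl]-3-oxocyclohex-1-ene-1-carboxylate
Conditions: TBSCl, imidazole, DMF, 23 °C
Reagents that add atoms: tert-butyldimethylsilyl chloride CC(C)(C)[Si](C)(C)Cl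
Why: Standard silylation of the primary alcohol, which must survive the base, hydride and peracid steps and is removed by fluoride in step 16.

Step 7
Reactants: 10 methyl 2-[(2S)-5-(tert-butyldimethylsilyloxy)pentan-2-yl]-3-oxocyclohex-1-ene-1-carboxylate
Product: 12 methyl 2-[(2S)-5-(tert-butyldimethylsilyloxy)pentan-2-yl]-3-oxo-4-(phenylselanyl)cyclohex-1-ene-1-carboxylate (both C4 epimers), via lithium α′-dienolate 11 (not isolated)
Conditions: LiN(iPr)2 (1.05 equiv), THF, −78 °C; PhSeCl, −78 °C
Reagents that add atoms: phenylselenenyl chloride Cl[Se]c1ccccc1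
Why: Kinetic α′-deprotonation of the enone and selenenylation of the cross-conjugated enolate at C7; the new center needs no control because it becomes sp2 in step 9.

Step 8
Reactants: 12 methyl 2-[(2S)-5-(tert-butyldimethylsilyloxy)pentan-2-yl]-3-oxo-4-(phenylselanyl)cyclohex-1-ene-1-carboxylate
Product: 13 methyl (3R)-2-[(2S)-5-(tert-butyldimethylsilyloxy)pentan-2-yl]-3-hydroxy-4-(phenylselanyl)cyclohex-1-ene-1-carboxylate (both C4 epimers)
Conditions: (R)-2-methyl-CBS-oxazaborolidine (20 mol %), catecholborane, toluene, −78 °C; then MeOH/H2O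
Reagents that add atoms: none
Why: Corey–Bakshi–Shibata reduction, in which the (R)-oxazaborolidine should treat the tetrasubstituted alkenyl side as the large group and deliver hydride to the face that gives the C6 carbinol of the target for either C7 epimer (reagent control).

Step 9
Reactants: 13 methyl (3R)-2-[(2S)-5-(tert-butyldimethylsilyloxy)pentan-2-yl]-3-hydroxy-4-(phenylselanyl)cyclohex-1-ene-1-carboxylate
Product: 15 methyl (3S)-2-[(2S)-5-(tert-butyldimethylsilyloxy)pentan-2-yl]-3-hydroxycyclohexa-1,4-diene-1-carboxylate, via selenoxide 14 (not isolated)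
Conditions: H2O2 (30 % aq.), pyridine, CH2Cl2, 0 to 23 °C
Reagents that add atoms: none
Why: Selenide oxidation and selenoxide syn-elimination, which for a β-hydroxy selenoxide runs away from the carbinol and should give the C7=C8 alkene under nonacidic conditions that spare the dienol.

Step 10
Reactants: 15 methyl (3S)-2-[(2S)-5-(tert-butyldimethylsilyloxy)pentan-2-yl]-3-hydroxycyclohexa-1,4-diene-1-carboxylate
Product: 16 methyl (3S)-3-{[(bromomethyl)dimethylsilyl]oxy}-2-[(2S)-5-(tert-butyldimethylsilyloxy)pentan-2-yl]cyclohexa-1,4-diene-1-carboxylate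
Conditions: BrCH2SiMe2Cl, imidazole, CH2Cl2, 0 °C
Reagents that add atoms: (bromomethyl)chlorodimethylsilane C[Si](C)(Cl)CBr
Why: Silylation of the carbinol gives a nonparticipating ether for the epoxidation and the silicon anchor of the later tether.

Step 11
Reactants: 16 methyl (3S)-3-{[(bromomethyl)dimethylsilyl]oxy}-2-[(2S)-5-(tert-butyldimethylsilyloxy)pentan-2-yl]cyclohexa-1,4-diene-1-carboxylate
Product: 17 methyl (3R,4R,5R)-3-{[(bromomethyl)dimethylsilyl]oxy}-2-[(2S)-5-(tert-butyldimethylsilyloxy)pentan-2-yl]-4,5-epoxycyclohex-1-ene-1-carboxylate (epoxide anti to the silyloxy group)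
Conditions: mCPBA, NaHCO3, CH2Cl2, 0 °C
Reagents that add atoms: 3-chloroperoxybenzoic acid OOC(=O)c1cccc(Cl)c1
Why: Prilezhaev epoxidation, which should occur only at the cis-disubstituted C7=C8 alkene (the enoate alkene is deactivated) and from the face anti to the pseudoaxial silyloxy group, setting C7 and C8.

Step 12
Reactants: 17 methyl (3R,4R,5R)-3-{[(bromomethyl)dimethylsilyl]oxy}-2-[(2S)-5-(tert-butyldimethylsilyloxy)pentan-2-yl]-4,5-epoxycyclohex-1-ene-1-carboxylate
Product: 18 [(3R,4R,5R)-3-{[(bromomethyl)dimethylsilyl]oxy}-2-[(2S)-5-(tert-butyldimethylsilyloxy)pentan-2-yl]-4,5-epoxycyclohex-1-en-1-yl]methanol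
Conditions: iBu2AlH (2.5 equiv), CH2Cl2, −78 °C; Rochelle salt work-up
Reagents that add atoms: none
Why: Hydride reduction of the conjugated ester to the allylic alcohol at −78 °C, where epoxide, alkyl bromide and silyl ethers should survive.

Step 13
Reactants: 18 [(3R,4R,5R)-3-{[(bromomethyl)dimethylsilyl]oxy}-2-[(2S)-5-(tert-butyldimethylsilyloxy)pentan-2-yl]-4,5-epoxycyclohex-1-en-1-yl]methanol; 19 methyl (phenylsulfonyl)acetate
Product: 21 tethered epoxide (18 with Si–CH2Br replaced by Si–CH2–CH(SO2Ph)CO2Me; both C11 epimers), via sodium methyl (phenylsulfonyl)acetate 20 (not isolated)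
Conditions: NaH (1.0 equiv per 19), DMF, 0 °C; then 18, NaI (cat.), 23 to 40 °C
Reagents that add atoms: none
Why: SN2 C-alkylation of the soft sulfonylacetate anion at the α-silyl primary bromide (Finkelstein-assisted); the anion is too weakly basic to deprotonate the alcohol or open the epoxide at this temperature.

Step 14
Reactants: 21 tethered epoxide
Product: 23 tricyclic sulfonyl lactone (1-oxa-2-silacyclohexane O6–Si–C13–C11–C7–C6; γ-lactone C11–C12(=O)–O8), via ring-opened hydroxy ester 22 (not isolated)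
Conditions: DBU (0.3 equiv), LiClO4 (2 equiv), 3 Å molecular sieves, MeCN, 50 °C
Reagents that add atoms: none
Why: Proposed new method: DBU with LiClO4 deprotonates the sulfonyl ester C–H of the tether, the carbanion attacks C7 of the lithium-activated epoxide in an SN2 reaction, and the C8 alkoxide then acylates itself on the methyl ester; the closest known reaction type is the intramolecular alkylation of nitrile-, sulfonyl- or malonate-stabilized carbanions by epoxides (Stork epoxynitrile cyclization), run here across a silyl ether tether of the kind used in silicon-tethered radical cyclizations. The 1-oxa-2-silacyclohexane closes in the 6-exo-tet mode through a chair transition state, and the γ-lactone closes by 5-exo-trig acyl substitution with loss of methanol. C7 is set by backside attack anti to the epoxide oxygen, which the tether permits only from the face of the C6 oxygen, so the C7–C11 bond ends cis to O6 and trans to O8; C8 keeps its epoxide C–O bond, and C11 is a transient quaternary center removed in step 16. The step needs attack at C7 and not at C8, which the three-atom O–Si–C tether secures because C8 would require a 7-endo closure. It also needs lactonization on O8 alone, which holds because O6 is locked in the silicon ring. In the chair the bulky sulfonyl group should sit anti to C8, which leaves the ester gauche to the C8 alkoxide for ring closure.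

Step 15
Reactants: 23 tricyclic sulfonyl lactone
Product: 24 C14 methacrylate of 23
Conditions: methacrylic anhydride, Et3N, DMAP (cat.), CH2Cl2, 0 °C
Reagents that add atoms: methacrylic anhydride C=C(C)C(=O)OC(=O)C(C)=C
Why: DMAP-catalysed acylation of the only free hydroxyl, the primary allylic C14–OH.

Step 16
Reactants: 24 C14 methacrylate of 23
Product: 25 diol (the target lacking both acetyl groups)
Conditions: Bu4NF (4 equiv), THF, 0 °C; pH 7 buffer
Reagents that add atoms: none
Why: Fluoride attack on silicon triggers the 1,2-elimination of the β-silyl sulfone (loss of benzenesulfinate) to the α-methylene lactone and also cleaves the Si–O6 bond and the TBS ether.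

Step 17
Reactants: 25 diol
Product: 26 target CNP0157277.1
Conditions: Ac2O, pyridine, DMAP (cat.), CH2Cl2, 23 °C
Reagents that add atoms: acetic anhydride CC(=O)OC(C)=O
Why: DMAP-catalysed acetylation of the C6 and C1 hydroxyls completes the target without touching a stereocenter.

**Compound list**

1 | (S)-citronellic acid, (3S)-3,7-dimethyloct-6-enoic acid | OC(=O)C[C@@H](C)CCC=C(C)C | starting material
2 | (4-ethoxy-4-oxobutyl)zinc bromide | CCOC(=O)CCC[Zn]Br | starting material
3 | (S)-citronelloyl chloride | ClC(=O)C[C@@H](C)CCC=C(C)C | intermediate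
4 | ethyl (7S)-7,11-dimethyl-5-oxododec-10-enoate | CCOC(=O)CCCC(=O)C[C@@H](C)CCC=C(C)C | intermediate
5 | 2-[(2S)-6-methylhept-5-en-2-yl]cyclohexane-1,3-dione | O=C1CCCC(=O)C1[C@@H](C)CCC=C(C)C | intermediate
6 | 2-[(2S)-6-methylhept-5-en-2-yl]-3-oxocyclohex-1-en-1-yl trifluoromethanesulfonate | O=C1CCCC(OS(=O)(=O)C(F)(F)F)=C1[C@@H](C)CCC=C(C)C | intermediate
7 | methyl 2-[(2S)-6-methylhept-5-en-2-yl]-3-oxocyclohex-1-ene-1-carboxylate | COC(=O)C1=C([C@@H](C)CCC=C(C)C)C(=O)CCC1 | intermediate
8 | methyl 3-oxo-2-[(2S)-5-oxopentan-2-yl]cyclohex-1-ene-1-carboxylate | COC(=O)C1=C([C@@H](C)CCC=O)C(=O)CCC1 | intermediate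
9 | methyl 2-[(2S)-5-hydroxypentan-2-yl]-3-oxocyclohex-1-ene-1-carboxylate | COC(=O)C1=C([C@@H](C)CCCO)C(=O)CCC1 | intermediate
10 | methyl 2-[(2S)-5-(tert-butyldimethylsilyloxy)pentan-2-yl]-3-oxocyclohex-1-ene-1-carboxylate | COC(=O)C1=C([C@@H](C)CCCO[Si](C)(C)C(C)(C)C)C(=O)CCC1 | intermediate
11 | lithium α′-dienolate of 10 (O-lithio, ring C3=C4) | [Li+].COC(=O)C1=C([C@@H](C)CCCO[Si](C)(C)C(C)(C)C)C([O-])=CCC1 | intermediate
12 | methyl 2-[(2S)-5-(tert-butyldimethylsilyloxy)pentan-2-yl]-3-oxo-4-(phenylselanyl)cyclohex-1-ene-1-carboxylate, both C4 epimers | COC(=O)C1=C([C@@H](C)CCCO[Si](C)(C)C(C)(C)C)C(=O)C([Se]c2ccccc2)CC1 | intermediate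
13 | methyl (3R)-2-[(2S)-5-(tert-butyldimethylsilyloxy)pentan-2-yl]-3-hydroxy-4-(phenylselanyl)cyclohex-1-ene-1-carboxylate, both C4 epimers | COC(=O)C1=C([C@@H](C)CCCO[Si](C)(C)C(C)(C)C)[C@@H](O)C([Se]c2ccccc2)CC1 | intermediate
14 | selenoxide of 13 | COC(=O)C1=C([C@@H](C)CCCO[Si](C)(C)C(C)(C)C)[C@@H](O)C([Se](=O)c2ccccc2)CC1 | intermediate
15 | methyl (3S)-2-[(2S)-5-(tert-butyldimethylsilyloxy)pentan-2-yl]-3-hydroxycyclohexa-1,4-diene-1-carboxylate | COC(=O)C1=C([C@@H](C)CCCO[Si](C)(C)C(C)(C)C)[C@@H](O)C=CC1 | intermediate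
16 | methyl (3S)-3-{[(bromomethyl)dimethylsilyl]oxy}-2-[(2S)-5-(tert-butyldimethylsilyloxy)pentan-2-yl]cyclohexa-1,4-diene-1-carboxylate | COC(=O)C1=C([C@@H](C)CCCO[Si](C)(C)C(C)(C)C)[C@@H](O[Si](C)(C)CBr)C=CC1 | intermediate
17 | methyl (3R,4R,5R)-3-{[(bromomethyl)dimethylsilyl]oxy}-2-[(2S)-5-(tert-butyldimethylsilyloxy)pentan-2-yl]-4,5-epoxycyclohex-1-ene-1-carboxylate, epoxide anti to the silyloxy group | COC(=O)C1=C([C@@H](C)CCCO[Si](C)(C)C(C)(C)C)[C@@H](O[Si](C)(C)CBr)[C@@H]2O[C@@H]2C1 | intermediate
18 | [(3R,4R,5R)-3-{[(bromomethyl)dimethylsilyl]oxy}-2-[(2S)-5-(tert-butyldimethylsilyloxy)pentan-2-yl]-4,5-epoxycyclohex-1-en-1-yl]methanol | OCC1=C([C@@H](C)CCCO[Si](C)(C)C(C)(C)C)[C@@H](O[Si](C)(C)CBr)[C@@H]2O[C@@H]2C1 | intermediate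
19 | methyl (phenylsulfonyl)acetate | COC(=O)CS(=O)(=O)c1ccccc1 | starting material
20 | sodium methyl (phenylsulfonyl)acetate | [Na+].COC(=O)[CH-]S(=O)(=O)c1ccccc1 | intermediate
21 | tethered epoxide: 18 with the silicon CH2 bonded to CH(SO2Ph)CO2Me (C13–C11), both C11 epimers | OCC1=C([C@@H](C)CCCO[Si](C)(C)C(C)(C)C)[C@@H](O[Si](C)(C)CC(C(=O)OC)S(=O)(=O)c2ccccc2)[C@@H]3O[C@@H]3C1 | intermediate
22 | ring-opened hydroxy ester: 1-oxa-2-silacyclohexane closed by C7–C11 (cis to O6), C8–OH trans to C11, C11 bearing SO2Ph and CO2Me | OCC1=C([C@@H](C)CCCO[Si](C)(C)C(C)(C)C)[C@H]2O[Si](C)(C)C[C@@](S(=O)(=O)c3ccccc3)(C(=O)OC)[C@H]2[C@H](O)C1 | intermediate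
23 | tricyclic sulfonyl lactone: 22 with CO2Me closed onto O8 as a trans-fused γ-lactone, C14–OH free | OCC1=C([C@@H](C)CCCO[Si](C)(C)C(C)(C)C)[C@H]2O[Si](C)(C)C[C@@]3(S(=O)(=O)c4ccccc4)C(=O)O[C@H](C1)[C@@H]23 | intermediate
24 | C14 methacrylate of 23 | C=C(C)C(=O)OCC1=C([C@@H](C)CCCO[Si](C)(C)C(C)(C)C)[C@H]2O[Si](C)(C)C[C@@]3(S(=O)(=O)c4ccccc4)C(=O)O[C@H](C1)[C@@H]23 | intermediate
25 | diol: the target with free C6–OH and C1–OH | C=C(C)C(=O)OCC1=C([C@@H](C)CCCO)[C@@H](O)[C@H]2C(=C)C(=O)O[C@@H]2C1 | intermediate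
26 | target CNP0157277.1, [(3aS,4S,7aR)-4-acetoxy-5-[(2S)-5-acetoxypentan-2-yl]-3-methylidene-2-oxo-2,3,3a,4,7,7a-hexahydro-1-benzofuran-6-yl]methyl 2-methylprop-2-enoate | C=C(C)C(=O)OCC1=C([C@@H](C)CCCOC(C)=O)[C@@H](OC(C)=O)[C@H]2C(=C)C(=O)O[C@@H]2C1 | target

**Step count and risks**

Total step count: 17. Longest linear sequence: 17 steps (from 1).

Steps most likely to fail:

Step 14 (Proposed new method). The doubly stabilized carbanion may open the epoxide too slowly, so that desilylation or epoxide isomerization takes over, or the C11 epimer that forms may hold its ester away from O8 so that the lactone does not close. The fallback uses a harder, epimerizable nucleophile and known reactions, sets out from 18 and returns at 26. Alkylation of the bromide with LiCH2CN (from MeCN and LiN(iPr)2, THF, −78 to −20 °C) should give the nitrile-tethered epoxide F1. A Stork epoxynitrile cyclization with KN(SiMe3)2 (THF, −78 to 0 °C) should give the cyclic iminolactone F2, which buffered aqueous acetic acid hydrolyses to the tricyclic lactone F3 with an epimerizable C11–H. Methacrylation as in step 15 gives the methacrylate F4. Tamao–Fleming oxidation (KF, KHCO3, H2O2, THF/MeOH, then Bu4NF) should give the triol F5 with C13–OH, C6–OH and C1–OH. Acetylation (Ac2O, pyridine, DMAP) gives the triacetate F6, and DBU in CH2Cl2 eliminates the β-acetoxy group (E1cB) to give 26.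

Step 8. Facial selectivity may be poor because the selenium-bearing α′ side can compete with the alkenyl side as the large group. The fallback replaces catalyst control by separation and stereoconvergence; it sets out from 12 and returns at 17. Luche reduction (NaBH4, CeCl3·7H2O, MeOH, −40 °C) gives 13 mixed with its carbinol epimer F7. Oxidation as in step 9 gives, via 14 and the epimeric selenoxide F8, dienol 15 and its C3 epimer F9, which are diastereomers and separable; 15 continues as in the route. For F9, hydroxyl-directed epoxidation (VO(acac)2, tBuOOH, CH2Cl2) should give the syn-epoxy alcohol F10, whose epoxide has the configuration required in 17. Mitsunobu inversion (4-nitrobenzoic acid, PPh3, DIAD) gives the inverted ester F11, methanolysis (K2CO3, MeOH) gives the anti-epoxy alcohol F12, and silylation as in step 10 gives 17.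

Step 16. Once fluoride frees the C6 alkoxide next to the new α-methylene lactone, base-mediated migration of the lactone to O6 or conjugate re-addition of benzenesulfinate may erode the product. The fallback unmasks and acylates first and eliminates last, so that no free hydroxyl meets the Michael acceptor; it sets out from 24 and returns at 26. Acidic methanolysis (PPTS, MeOH, 0 to 23 °C) should cleave the Si–O6 bond and the TBS ether but leave the C13–Si bond and the sulfone, giving the diol F13. Acetylation as in step 17 gives the diacetate F14, and CsF in MeCN then triggers the β-silyl sulfone elimination to give 26.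

**Further compounds**

F1 | step 14 | nitrile-tethered epoxide: 18 with Si–CH2Br replaced by Si–CH2CH2CN | OCC1=C([C@@H](C)CCCO[Si](C)(C)C(C)(C)C)[C@@H](O[Si](C)(C)CCC#N)[C@@H]2O[C@@H]2C1
F2 | step 14 | cyclic iminolactone from the epoxynitrile cyclization (not isolated) | OCC1=C([C@@H](C)CCCO[Si](C)(C)C(C)(C)C)[C@H]2O[Si](C)(C)C[C@H]3C(=N)O[C@H](C1)[C@@H]23
F3 | step 14 | tricyclic lactone with C11–H (analogue of 23 without the sulfonyl group) | OCC1=C([C@@H](C)CCCO[Si](C)(C)C(C)(C)C)[C@H]2O[Si](C)(C)C[C@H]3C(=O)O[C@H](C1)[C@@H]23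
F4 | step 14 | C14 methacrylate of F3 | C=C(C)C(=O)OCC1=C([C@@H](C)CCCO[Si](C)(C)C(C)(C)C)[C@H]2O[Si](C)(C)C[C@H]3C(=O)O[C@H](C1)[C@@H]23
F5 | step 14 | triol: α-(hydroxymethyl) lactone with free C6–OH and C1–OH | C=C(C)C(=O)OCC1=C([C@@H](C)CCCO)[C@@H](O)[C@H]2[C@@H](CO)C(=O)O[C@@H]2C1
F6 | step 14 | triacetate of F5 | C=C(C)C(=O)OCC1=C([C@@H](C)CCCOC(C)=O)[C@@H](OC(C)=O)[C@H]2[C@@H](COC(C)=O)C(=O)O[C@@H]2C1
F7 | step 8 | carbinol epimer of 13 (both C4 epimers) | COC(=O)C1=C([C@@H](C)CCCO[Si](C)(C)C(C)(C)C)[C@H](O)C([Se]c2ccccc2)CC1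
F8 | step 8 | selenoxide of F7 (not isolated) | COC(=O)C1=C([C@@H](C)CCCO[Si](C)(C)C(C)(C)C)[C@H](O)C([Se](=O)c2ccccc2)CC1
F9 | step 8 | C3 epimer of dienol 15 | COC(=O)C1=C([C@@H](C)CCCO[Si](C)(C)C(C)(C)C)[C@H](O)C=CC1
F10 | step 8 | syn-epoxy alcohol (4,5-epoxide cis to the 3-hydroxyl) | COC(=O)C1=C([C@@H](C)CCCO[Si](C)(C)C(C)(C)C)[C@H](O)[C@@H]2O[C@@H]2C1
F11 | step 8 | 4-nitrobenzoate with inverted C3 (epoxide anti to the ester oxygen) | COC(=O)C1=C([C@@H](C)CCCO[Si](C)(C)C(C)(C)C)[C@@H](OC(=O)c2ccc(cc2)[N+](=O)[O-])[C@@H]3O[C@@H]3C1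
F12 | step 8 | anti-epoxy alcohol (desilyl 17) | COC(=O)C1=C([C@@H](C)CCCO[Si](C)(C)C(C)(C)C)[C@@H](O)[C@@H]2O[C@@H]2C1
F13 | step 16 | diol with C6–OH and C1–OH free, C11 still bearing SO2Ph and CH2SiMe2OMe | C=C(C)C(=O)OCC1=C([C@@H](C)CCCO)[C@@H](O)[C@H]2[C@](C[Si](C)(C)OC)(S(=O)(=O)c3ccccc3)C(=O)O[C@@H]2C1
F14 | step 16 | diacetate of F13 | C=C(C)C(=O)OCC1=C([C@@H](C)CCCOC(C)=O)[C@@H](OC(C)=O)[C@H]2[C@](C[Si](C)(C)OC)(S(=O)(=O)c3ccccc3)C(=O)O[C@@H]2C1
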